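The side chain is cut between C2′ (the allylic CH2 two carbons from the quaternary C2 of the pyran ring) and C3′ (the vinylic CH of the Δ3′ olefin). C1′–C2′ is read as a vinyl group on C2, the only monosubstituted alkene of a 2-vinyl-2H-chromene, and C3′ as the iodine-bearing carbon of an (E)-alkenyl iodide made by syn-methylalumination of a geranyl-derived enyne. One-pot 9-BBN hydroboration/B-alkyl Suzuki–Miyaura coupling joins the C13 chromene and the C14 triene and carries the E geometry through. C2 is set beforehand by Pd-catalysed asymmetric etherification of isoprene monoepoxide with an o-vinylphenol; ring-closing metathesis then builds the pyran ring.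

Key step: step 10

Remark (assumption): the absolute sense of the Pd-catalysed etherification in step 4 is not derived here. Both antipodes of the ligand are commercial, and the one that delivers (R)-6 is used. No later step breaks a bond at C2, so all later descriptors follow from (R)-6.

Remark: 2H-chromenes can ring-open reversibly to o-quinone methides under UV light or strong heating, which would racemise C2. Compounds 7–9 and 16–18 are therefore handled in the dark and not heated above about 50 °C.

Step 1
Reactants: 1 methylhydroquinone (2-methylbenzene-1,4-diol)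
Product: 2 2-methyl-4-{[tri(propan-2-yl)silyl]oxy}phenol
Conditions: TIPSCl (1.0 equiv, slow addition), imidazole (2 equiv), DMF, −10 → 0 °C
Reagents that add atoms: chlorotri(propan-2-yl)silane (TIPSCl), CC(C)[Si](Cl)(C(C)C)C(C)C
Why: Silyl ether formation under steric control: the bulky silyl chloride should react faster at O4 (flanked by two ring hydrogens) than at O1 (next to the methyl group), and the minor regioisomer and bis-silyl ether are removed by chromatography.

Step 2
Reactants: 2 2-methyl-4-{[tri(propan-2-yl)silyl]oxy}phenol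
Product: 3 2-hydroxy-3-methyl-5-{[tri(propan-2-yl)silyl]oxy}benzaldehyde
Conditions: MgCl2, Et3N, (CH2O)n, MeCN, reflux
Reagents that add atoms: paraformaldehyde (as formaldehyde), C=O
Why: Magnesium-mediated ortho-formylation (Casnati–Skattebøl): the magnesium phenoxide delivers formaldehyde to C6, the only free position ortho to the hydroxyl, and a second formaldehyde oxidises the benzylic alkoxide to the aldehyde by hydride transfer.

Step 3
Reactants: 3 2-hydroxy-3-methyl-5-{[tri(propan-2-yl)silyl]oxy}benzaldehyde
Product: 4 2-ethenyl-6-methyl-4-{[tri(propan-2-yl)silyl]oxy}phenol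
Conditions: Ph3PCH3Br (2.6 equiv), n-BuLi (2.5 equiv), THF, 0 °C → rt
Reagents that add atoms: methyltriphenylphosphonium bromide, [Br-].C[P+](c1ccccc1)(c1ccccc1)c1ccccc1
Why: Wittig methylenation with an excess of ylide (the first equivalent only deprotonates the phenol) converts the aryl aldehyde into the styrene needed for ring closure.

Step 4
Reactants: 4 2-ethenyl-6-methyl-4-{[tri(propan-2-yl)silyl]oxy}phenol; 5 racemic 2-ethenyl-2-methyloxirane (isoprene monoepoxide)
Product: 6 (2R)-2-(2-ethenyl-6-methyl-4-{[tri(propan-2-yl)silyl]oxy}phenoxy)-2-methylbut-3-en-1-ol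
Conditions: Pd2(dba)3·CHCl3 (1 mol %), Trost DACH-phenyl ligand (3 mol %, the antipode that gives (R)-6), CH2Cl2, rt
Reagents that add atoms: none
Why: Pd-catalysed asymmetric allylic etherification (Tsuji–Trost, dynamic kinetic asymmetric transformation of a vinyl epoxide): ionisation of 5 gives a π-allyl-Pd alkoxide whose diastereomers interconvert by π–σ–π faster than they are trapped, the alkoxide deprotonates the phenol, and the ion-paired phenoxide attacks the proximal, fully substituted terminus inside the chiral pocket of the ligand, which sets C2 under catalyst control.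

Step 5
Reactants: 6 (2R)-2-(2-ethenyl-6-methyl-4-{[tri(propan-2-yl)silyl]oxy}phenoxy)-2-methylbut-3-en-1-ol
Product: 7 [(2R)-2,8-dimethyl-6-{[tri(propan-2-yl)silyl]oxy}-2H-chromen-2-yl]methanol
Conditions: Grubbs II (3 mol %), CH2Cl2 (0.01 M), 40 °C
Reagents that add atoms: none
Why: Ring-closing metathesis between the styrene and the vinyl group on the quaternary carbon closes the six-membered 2H-pyran ring with loss of ethene; no bond at the stereocentre is broken, so its configuration is kept.

Step 6
Reactants: 7 [(2R)-2,8-dimethyl-6-{[tri(propan-2-yl)silyl]oxy}-2H-chromen-2-yl]methanol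
Product: 8 (2R)-2,8-dimethyl-6-{[tri(propan-2-yl)silyl]oxy}-2H-chromene-2-carbaldehyde
Conditions: Dess–Martin periodinane (1.3 equiv), CH2Cl2, 0 °C → rt
Reagents that add atoms: none
Why: Dess–Martin oxidation of the neopentyl-type primary alcohol gives an aldehyde that has no α-hydrogen and so cannot epimerise.

Step 7
Reactants: 8 (2R)-2,8-dimethyl-6-{[tri(propan-2-yl)silyl]oxy}-2H-chromene-2-carbaldehyde
Product: 9 {[(2S)-2-ethenyl-2,8-dimethyl-2H-chromen-6-yl]oxy}tri(propan-2-yl)silane
Conditions: Ph3PCH3Br (1.5 equiv), n-BuLi (1.4 equiv), THF, −78 → 0 °C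
Reagents that add atoms: methyltriphenylphosphonium bromide, [Br-].C[P+](c1ccccc1)(c1ccccc1)c1ccccc1
Why: Wittig methylenation gives the terminal vinyl group on C2; the descriptor changes from R to S only because the CIP ranking of the substituents changes.

Step 8
Reactants: 10 geranyl bromide ((2E)-1-bromo-3,7-dimethylocta-2,6-diene); 11 propargyl bromide (3-bromoprop-1-yne)
Product: 13 (5E)-6,10-dimethylundeca-5,9-dien-1-yne, via 1,3-dilithiopropyne 12 (not isolated)
Conditions: 11, n-BuLi (2 equiv), TMEDA, Et2O/hexane, −78 °C; then 10, −78 °C → rt; aq. NH4Cl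
Reagents that add atoms: none
Why: Alkylation of 1,3-dilithiopropyne (from bromine–lithium exchange and acetylenic deprotonation of 11) at its more reactive propargylic carbanion by SN2 displacement of the primary allylic bromide, which leaves the (E)-olefin untouched.

Step 9
Reactants: 13 (5E)-6,10-dimethylundeca-5,9-dien-1-yne
Product: 15 (1E,5E)-1-iodo-2,6,10-trimethylundeca-1,5,9-triene, via alkenyldimethylalane 14 (not isolated)
Conditions: Me3Al (2 equiv), Cp2ZrCl2 (0.25 equiv), CH2Cl2, 0 °C → rt; then I2, THF, −30 → 0 °C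
Reagents that add atoms: trimethylaluminium, C[Al](C)C; iodine, II
Why: Negishi zirconium-catalysed carboalumination: syn addition of Me–Al across the terminal alkyne puts methyl on the internal and aluminium on the terminal carbon, and iodinolysis of the C–Al bond with retention gives the (E)-alkenyl iodide.

Step 10
Reactants: 9 {[(2S)-2-ethenyl-2,8-dimethyl-2H-chromen-6-yl]oxy}tri(propan-2-yl)silane; 15 (1E,5E)-1-iodo-2,6,10-trimethylundeca-1,5,9-triene
Product: 17 {[(2S)-2,8-dimethyl-2-[(3E,7E)-4,8,12-trimethyltrideca-3,7,11-trien-1-yl]-2H-chromen-6-yl]oxy}tri(propan-2-yl)silane, via B-alkyl-9-BBN borane 16 (not isolated)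
Conditions: 9-BBN dimer (0.6 equiv), THF, 0 °C → rt; then 15 (1.1 equiv), PdCl2(dppf)·CH2Cl2 (5 mol %), AsPh3 (10 mol %), Cs2CO3 (3 equiv), degassed DMF/THF/H2O, rt, dark
Reagents that add atoms: none
Why: 9-BBN adds B–H across the C1′=C2′ vinyl group of 9 with boron on the terminal carbon, and the base-activated borane 16 then transfers its primary alkyl group to the alkenyl–Pd(II) iodide formed by oxidative addition of Pd(0) into the C–I bond of 15, reductive elimination forging the C(sp3)–C(sp2) bond. The closest known reaction type is the B-alkyl Suzuki–Miyaura coupling of primary alkyl-9-BBN reagents with (E)-2-methylalk-1-enyl iodides (Johnson–Danishefsky conditions). No ring is closed and no stereocentre is created: the (E) geometry of the new trisubstituted olefin is fixed in 15 and kept because oxidative addition and reductive elimination both proceed with retention, while C2 is not touched. The step needs chemoselective hydroboration of the vinyl group in the presence of the C3=C4 styrenyl olefin; the terminal monosubstituted alkene should react with the bulky dialkylborane far faster than the cis-disubstituted conjugated ring olefin, and boron ends γ (not β) to the ring oxygen, so no β-alkoxy elimination can follow. Only the primary alkyl group should leave boron, since the secondary bicyclic B–C bonds of 9-BBN transmetalate much more slowly, and dppf/AsPh3 favour reductive elimination over β-hydride elimination.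

Step 11
Reactants: 17 {[(2S)-2,8-dimethyl-2-[(3E,7E)-4,8,12-trimethyltrideca-3,7,11-trien-1-yl]-2H-chromen-6-yl]oxy}tri(propan-2-yl)silane
Product: 18 (2S)-2,8-dimethyl-2-[(3E,7E)-4,8,12-trimethyltrideca-3,7,11-trien-1-yl]-2H-chromen-6-ol
Conditions: TBAF (1.1 equiv), AcOH (1.1 equiv), THF, 0 °C, argon, dark
Reagents that add atoms: none
Why: Fluoride cleavage of the aryl silyl ether (Si–F bond formation), buffered with acetic acid and run under argon so that the electron-rich phenol is released without oxidation or base-induced side reactions.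

Compound list
1 | methylhydroquinone (2-methylbenzene-1,4-diol) | Cc1cc(O)ccc1O | starting material
2 | 2-methyl-4-{[tri(propan-2-yl)silyl]oxy}phenol | Cc1cc(O[Si](C(C)C)(C(C)C)C(C)C)ccc1O | intermediate
3 | 2-hydroxy-3-methyl-5-{[tri(propan-2-yl)silyl]oxy}benzaldehyde | Cc1cc(O[Si](C(C)C)(C(C)C)C(C)C)cc(C=O)c1O | intermediate
4 | 2-ethenyl-6-methyl-4-{[tri(propan-2-yl)silyl]oxy}phenol | Cc1cc(O[Si](C(C)C)(C(C)C)C(C)C)cc(C=C)c1O | intermediate
5 | racemic 2-ethenyl-2-methyloxirane (isoprene monoepoxide) | CC1(C=C)CO1 | starting material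
6 | (2R)-2-(2-ethenyl-6-methyl-4-{[tri(propan-2-yl)silyl]oxy}phenoxy)-2-methylbut-3-en-1-ol | C=C[C@](C)(CO)Oc1c(C)cc(O[Si](C(C)C)(C(C)C)C(C)C)cc1C=C | intermediate
7 | [(2R)-2,8-dimethyl-6-{[tri(propan-2-yl)silyl]oxy}-2H-chromen-2-yl]methanol | OC[C@@]1(C)C=Cc2cc(O[Si](C(C)C)(C(C)C)C(C)C)cc(C)c2O1 | intermediate
8 | (2R)-2,8-dimethyl-6-{[tri(propan-2-yl)silyl]oxy}-2H-chromene-2-carbaldehyde | O=C[C@@]1(C)C=Cc2cc(O[Si](C(C)C)(C(C)C)C(C)C)cc(C)c2O1 | intermediate
9 | {[(2S)-2-ethenyl-2,8-dimethyl-2H-chromen-6-yl]oxy}tri(propan-2-yl)silane | C=C[C@@]1(C)C=Cc2cc(O[Si](C(C)C)(C(C)C)C(C)C)cc(C)c2O1 | intermediate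
10 | geranyl bromide ((2E)-1-bromo-3,7-dimethylocta-2,6-diene) | CC(C)=CCC/C(C)=C/CBr | starting material
11 | propargyl bromide (3-bromoprop-1-yne) | C#CCBr | starting material
12 | 1,3-dilithiopropyne | [Li]CC#C[Li] | intermediate
13 | (5E)-6,10-dimethylundeca-5,9-dien-1-yne | CC(C)=CCC/C(C)=C/CCC#C | intermediate
14 | dimethyl[(1E,5E)-2,6,10-trimethylundeca-1,5,9-trien-1-yl]alane | CC(C)=CCC/C(C)=C/CC/C(C)=C/[Al](C)C | intermediate
15 | (1E,5E)-1-iodo-2,6,10-trimethylundeca-1,5,9-triene | CC(C)=CCC/C(C)=C/CC/C(C)=C/I | intermediate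
16 | 9-{2-[(2S)-2,8-dimethyl-6-{[tri(propan-2-yl)silyl]oxy}-2H-chromen-2-yl]ethyl}-9-borabicyclo[3.3.1]nonane | C1CCC2CCCC1B2CC[C@@]3(C)C=Cc4cc(O[Si](C(C)C)(C(C)C)C(C)C)cc(C)c4O3 | intermediate
17 | {[(2S)-2,8-dimethyl-2-[(3E,7E)-4,8,12-trimethyltrideca-3,7,11-trien-1-yl]-2H-chromen-6-yl]oxy}tri(propan-2-yl)silane | CC(C)=CCC/C(C)=C/CC/C(C)=C/CC[C@@]1(C)C=Cc2cc(O[Si](C(C)C)(C(C)C)C(C)C)cc(C)c2O1 | intermediate
18 | (2S)-2,8-dimethyl-2-[(3E,7E)-4,8,12-trimethyltrideca-3,7,11-trien-1-yl]-2H-chromen-6-ol | CC(C)=CCC/C(C)=C/CC/C(C)=C/CC[C@@]1(C)C=Cc2cc(O)cc(C)c2O1 | target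

Total step count: 11. Longest linear sequence: 9 steps (steps 1–7, 10, 11, from methylhydroquinone); the alkenyl iodide takes 2 steps (8, 9).

Steps most likely to fail

Step 4. The doubly ortho-substituted phenoxide may attack the fully substituted allyl terminus slowly, so that attack at the primary terminus and poor facial discrimination erode regio- and enantiocontrol. The fallback sets out from 2 (with 5) and comes back at 9. The less hindered phenol 2, with one ortho substituent, is used as the nucleophile with 5 and the antipodal ligand. This should give (2S)-2-methyl-2-(2-methyl-4-{[tri(propan-2-yl)silyl]oxy}phenoxy)but-3-en-1-ol F1. In this series the vinyl group is kept as the future C1′=C2′ and the hydroxymethyl carbon becomes C3. Dess–Martin oxidation should give (2S)-2-methyl-2-(2-methyl-4-{[tri(propan-2-yl)silyl]oxy}phenoxy)but-3-enal F2. Homologation with lithiated trimethylsilyldiazomethane (Colvin rearrangement, THF, −78 °C → rt) should give the aryl propargyl ether {3-methyl-4-{[(3S)-3-methylpent-1-en-4-yn-3-yl]oxy}phenoxy}tri(propan-2-yl)silane F3. Gold(I)-catalysed 6-endo hydroarylation ([JohnPhosAu(MeCN)]SbF6, CH2Cl2, 0 °C) onto the one free ortho position should then close the pyran ring without breaking the C2–O bond and deliver 9.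

Step 10. Alkyl transfer from boron to palladium may be slow under the aqueous base the coupling needs, so that protodeboronation and base-induced loss of the aryl silyl ether run ahead of C–C bond formation. The fallback sets out from 9 and comes back at 17, forming the same bond by an anhydrous Negishi coupling. Hydroboration of 9 with 9-BBN and oxidation with NaBO3·4H2O should give 2-[(2S)-2,8-dimethyl-6-{[tri(propan-2-yl)silyl]oxy}-2H-chromen-2-yl]ethan-1-ol F4. I2/PPh3/imidazole should give {[(2S)-2-(2-iodoethyl)-2,8-dimethyl-2H-chromen-6-yl]oxy}tri(propan-2-yl)silane F5. Zinc insertion (Zn dust, LiCl, THF) should give {2-[(2S)-2,8-dimethyl-6-{[tri(propan-2-yl)silyl]oxy}-2H-chromen-2-yl]ethyl}(iodo)zinc F6, used without isolation. Coupling of this reagent with 15 under Pd(PPh3)4 in THF should give 17.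

Step 3. The ylide must add to an aldehyde that is deactivated as its ortho-phenoxide, and under the strongly basic conditions the aryl silyl ether can be cleaved or the electron-rich vinylphenol can oligomerise. The fallback sets out from 2 and comes back at 4. Ortho-bromination of 2 (NBS, CH2Cl2, −20 °C; the para position is blocked) should give 2-bromo-6-methyl-4-{[tri(propan-2-yl)silyl]oxy}phenol F7. Suzuki–Miyaura vinylation with potassium vinyltrifluoroborate (PdCl2(dppf), Cs2CO3, THF/H2O, 70 °C) should give 4 under mildly basic conditions.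

Further compounds
F1 | step 4 | (2S)-2-methyl-2-(2-methyl-4-{[tri(propan-2-yl)silyl]oxy}phenoxy)but-3-en-1-ol | C=C[C@@](C)(CO)Oc1ccc(O[Si](C(C)C)(C(C)C)C(C)C)cc1C
F2 | step 4 | (2S)-2-methyl-2-(2-methyl-4-{[tri(propan-2-yl)silyl]oxy}phenoxy)but-3-enal | C=C[C@@](C)(C=O)Oc1ccc(O[Si](C(C)C)(C(C)C)C(C)C)cc1C
F3 | step 4 | {3-methyl-4-{[(3S)-3-methylpent-1-en-4-yn-3-yl]oxy}phenoxy}tri(propan-2-yl)silane | C=C[C@@](C)(C#C)Oc1ccc(O[Si](C(C)C)(C(C)C)C(C)C)cc1C
F4 | step 10 | 2-[(2S)-2,8-dimethyl-6-{[tri(propan-2-yl)silyl]oxy}-2H-chromen-2-yl]ethan-1-ol | OCC[C@@]1(C)C=Cc2cc(O[Si](C(C)C)(C(C)C)C(C)C)cc(C)c2O1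
F5 | step 10 | {[(2S)-2-(2-iodoethyl)-2,8-dimethyl-2H-chromen-6-yl]oxy}tri(propan-2-yl)silane | ICC[C@@]1(C)C=Cc2cc(O[Si](C(C)C)(C(C)C)C(C)C)cc(C)c2O1
F6 | step 10 | {2-[(2S)-2,8-dimethyl-6-{[tri(propan-2-yl)silyl]oxy}-2H-chromen-2-yl]ethyl}(iodo)zinc | I[Zn]CC[C@@]1(C)C=Cc2cc(O[Si](C(C)C)(C(C)C)C(C)C)cc(C)c2O1
F7 | step 3 | 2-bromo-6-methyl-4-{[tri(propan-2-yl)silyl]oxy}phenol | Cc1cc(O[Si](C(C)C)(C(C)C)C(C)C)cc(Br)c1O
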